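**Retrosynthetic overview**
- Unit 1 is the 7-methoxyflavonol half and unit 2 the 5,7-dihydroxyflavonol half, each with rings A (benzo), C (pyranone) and B (2-aryl). The last operations are hydrogenolysis of four benzyl ethers and, before it, closure of ring C of unit 2 on the ring B aldehyde by Claisen–Schmidt condensation with a dibenzyl phloroacetophenone and Algar–Flynn–Oyamada oxidation.
- The route rests on ring A of unit 1: a benzene fused through C4a and C8a to the pyranone ring C, with C5–OH and C7–OMe meta to each other. It is cut at C8–C8a, C5–C6, C7–C8 and C4a–C5 into a 6-(diazoacetyl)-4-pyranone and methoxyacetylene (photo-Wolff benzannulation).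
- The diazoketone comes from comenic acid (ring C of unit 1 bought): bromination next to the enol, double benzylation, Suzuki–Miyaura coupling with the ring B boronate, ester cleavage, acylation of diazomethane.
- The diaryl ether between the two rings B is made first by SNAr of 2-(benzyloxy)-4-bromophenol on 4-fluoro-3-methoxybenzaldehyde; the aldehyde is carried as a dioxolane.
- Ring order: both rings B, ring C of unit 1 and ring A of unit 2 are bought; ring A of unit 1 is formed in the key step and ring C of unit 2 last.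

Key step: step 11

**Remarks on the chemistry**
- Ar stands throughout for 3-(benzyloxy)-4-[4-(1,3-dioxolan-2-yl)-2-methoxyphenoxy]phenyl.
- Flavone atoms are numbered O1, C2, C3, C4, C4a, C5 to C8, C8a.
- The dibenzyl phloroacetophenone of step 13 and 1-(2,6-dihydroxy-4-methoxyphenyl)ethanone (used in one fallback) are assumed to be purchasable.
- The target has no stereocentre; racemic intermediates are drawn as one enantiomer.

**Route**

Step 1
Reactants: 1 comenic acid (5-hydroxy-4-oxo-4H-pyran-2-carboxylic acid)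
Product: 2 6-bromo-5-hydroxy-4-oxo-4H-pyran-2-carboxylic acid
Conditions: Br2 (1.05 equiv), H2O, rt
Reagents that add atoms: bromine BrBr
Why: Electrophilic bromination of the enolic 3-hydroxy-4-pyranone should go at the only free carbon next to the hydroxyl (C6), as it does for kojic and comenic acid.

Step 2
Reactants: 2 6-bromo-5-hydroxy-4-oxo-4H-pyran-2-carboxylic acid
Product: 3 benzyl 5-(benzyloxy)-6-bromo-4-oxo-4H-pyran-2-carboxylate
Conditions: BnBr (2.3 equiv), K2CO3, DMF, 50 °C
Reagents that add atoms: benzyl bromide BrCc1ccccc1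
Why: Williamson O-alkylation of the acidic enol and alkylation of the carboxylate should both occur in one pot, giving a fully protected coupling partner.

Step 3
Reactants: 4 2-(benzyloxy)phenol
Product: 5 2-(benzyloxy)-4-bromophenol
Conditions: NBS (1.0 equiv), MeCN, 0 °C
Reagents that add atoms: N-bromosuccinimide O=C1CCC(=O)N1Br
Why: Electrophilic aromatic bromination should go para to the free hydroxyl, the stronger donor, which places bromine at the future C1' of ring B of unit 1.

Step 4
Reactants: 5 2-(benzyloxy)-4-bromophenol; 6 4-fluoro-3-methoxybenzaldehyde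
Product: 7 4-[2-(benzyloxy)-4-bromophenoxy]-3-methoxybenzaldehyde
Conditions: K2CO3, DMF, 120 °C
Reagents that add atoms: none
Why: Nucleophilic aromatic substitution (SNAr) of the fluoride para to the formyl group by the phenoxide builds the diaryl ether, and the unactivated aryl bromide is inert under these conditions.

Step 5
Reactants: 7 4-[2-(benzyloxy)-4-bromophenoxy]-3-methoxybenzaldehyde
Product: 8 2-{4-[2-(benzyloxy)-4-bromophenoxy]-3-methoxyphenyl}-1,3-dioxolane
Conditions: ethylene glycol, p-TsOH (cat.), toluene, reflux, Dean–Stark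
Reagents that add atoms: ethylene glycol OCCO
Why: Acid-catalysed acetalisation with azeotropic removal of water masks the aldehyde against the later borylation, hydroxide, diazomethane and ketene chemistry.

Step 6
Reactants: 8 2-{4-[2-(benzyloxy)-4-bromophenoxy]-3-methoxyphenyl}-1,3-dioxolane
Product: 9 2-Ar-4,4,5,5-tetramethyl-1,3,2-dioxaborolane (the pinacol boronate of ring B of unit 1)
Conditions: B2pin2, PdCl2(dppf) (cat.), KOAc, 1,4-dioxane, 90 °C
Reagents that add atoms: bis(pinacolato)diboron CC1(C)OB(OC1(C)C)B1OC(C)(C)C(C)(C)O1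
Why: Miyaura borylation of an electron-rich aryl bromide under acetate base is compatible with the acetal and the benzyl ether.

Step 7
Reactants: 3 benzyl 5-(benzyloxy)-6-bromo-4-oxo-4H-pyran-2-carboxylate; 9 2-Ar-4,4,5,5-tetramethyl-1,3,2-dioxaborolane
Product: 10 benzyl 6-Ar-5-(benzyloxy)-4-oxo-4H-pyran-2-carboxylate
Conditions: Pd(PPh3)4 (cat.), K3PO4, 1,4-dioxane/H2O (10:1), 70 °C
Reagents that add atoms: none
Why: Suzuki–Miyaura coupling; the C–Br bond of 3 is a vinylogous acyl bromide that should add readily to zerovalent palladium, and the phosphate base spares the dioxolane and largely the benzyl ester.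

Step 8
Reactants: 10 benzyl 6-Ar-5-(benzyloxy)-4-oxo-4H-pyran-2-carboxylate
Product: 11 lithium 6-Ar-5-(benzyloxy)-4-oxo-4H-pyran-2-carboxylate
Conditions: LiOH·H2O (1.05 equiv), THF/H2O, 0 °C; evaporate, triturate with Et2O, dry
Reagents that add atoms: lithium hydroxide [Li+].[OH-]
Why: Saponification at the ester carbonyl, activated by the electron-poor pyranone, should outrun hydroxide addition to the ring at 0 °C, and keeping the product as its salt avoids any acid contact with the dioxolane.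

Step 9
Reactants: 11 lithium 6-Ar-5-(benzyloxy)-4-oxo-4H-pyran-2-carboxylate
Product: 13 2-Ar-3-(benzyloxy)-6-(diazoacetyl)-4H-pyran-4-one, via mixed carbonic anhydride 12 (not isolated)
Conditions: i-BuOCOCl, THF/DMF, −15 °C; then CH2N2 (3 equiv), Et2O, −15 to 0 °C; excess CH2N2 swept out with N2
Reagents that add atoms: diazomethane C=[N+]=[N-]
Why: Acylation of diazomethane by a mixed carbonic anhydride (first stage of the Arndt–Eistert sequence) made directly from the carboxylate salt; the isobutyl carbonate leaving group takes up the proton and falls apart to isobutanol and CO2, so no acid is generated.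

Step 10
Reactants: 14 chloroacetaldehyde dimethyl acetal (2-chloro-1,1-dimethoxyethane)
Product: 17 methoxyacetylene (methoxyethyne), via chlorovinyl methyl ether 15 (not isolated), via sodium methoxyethynide 16 (not isolated)
Conditions: NaNH2 (3 equiv), liquid NH3, −33 °C; then sat. aq NaCl, −70 °C; distil into cold ClCH2CH2Cl
Reagents that add atoms: none
Why: Two successive base-induced eliminations (methanol, then HCl) give the ynol ether, held as its sodium acetylide until the aqueous quench, as in the standard preparation of alkoxyacetylenes from chloroacetals.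

Step 11
Reactants: 13 2-Ar-3-(benzyloxy)-6-(diazoacetyl)-4H-pyran-4-one; 17 methoxyacetylene
Product: 21 2-Ar-3-(benzyloxy)-5-hydroxy-7-methoxy-4H-chromen-4-one, via pyranonylketene 18 (not isolated), via vinylcyclobutenone 19 (not isolated), via dienylketene 20 (not isolated)
Conditions: 17 (5 equiv), ClCH2CH2Cl, 450 nm LEDs, 0 °C, sealed Pyrex tube, until 13 is consumed; excess 17 vented in an argon stream; then dark, 80 °C
Reagents that add atoms: none
Why: Proposed new method: light expels N2 from 13 and the pyranone carbon migrates (Wolff rearrangement, making the C8–C8a bond) to give ketene 18, whose vinyl arm is the pyranone C4a=C8a double bond, and 18 adds methoxyacetylene in a [2+2] cycloaddition (C5–C6 and C7–C8 bonds) to give 19. On warming in the dark 19 should open by four-electron electrocyclic ring opening to dienylketene 20, which closes ring A of unit 1 by a thermal disrotatory six-electron electrocyclisation (C4a–C5 bond) and tautomerises to the chelated phenol 21. The closest known reaction is the Danheiser benzannulation in its diazoketone (photo-Wolff) form with alkoxyalkynes, established for alkenyl, aryl and heteroaryl diazoketones but not for one whose vinyl arm is a 4-pyranone double bond. No stereocentre is formed. The step needs regiocontrol in the [2+2] addition, which the polarised ynol ether supplies because its unsubstituted nucleophilic carbon bonds to the ketene carbonyl carbon and so puts OMe on C7 and the ketene oxygen on C5, and it needs ring closure at one site only, which is secured because the carbon carrying the ketene arm has the ring oxygen as its other neighbour. Light of 450 nm should excite only the diazoketone, and the flavone chromophore appears only in the dark thermal stage.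

Step 12
Reactants: 21 2-Ar-3-(benzyloxy)-5-hydroxy-7-methoxy-4H-chromen-4-one
Product: 22 4-{2-(benzyloxy)-4-[3-(benzyloxy)-5-hydroxy-7-methoxy-4-oxo-4H-chromen-2-yl]phenoxy}-3-methoxybenzaldehyde
Conditions: 1 M aq HCl, THF, rt
Reagents that add atoms: water O
Why: Acid-catalysed acetal hydrolysis frees the aldehyde on ring B of unit 2, while benzyl ethers, the diaryl ether and the flavone are stable to dilute acid.

Step 13
Reactants: 22 4-{2-(benzyloxy)-4-[3-(benzyloxy)-5-hydroxy-7-methoxy-4-oxo-4H-chromen-2-yl]phenoxy}-3-methoxybenzaldehyde; 23 1-[2,4-bis(benzyloxy)-6-hydroxyphenyl]ethanone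
Product: 24 (E)-4',6'-bis(benzyloxy)-2'-hydroxychalcone built on the formyl-bearing ring of 22 (unit 1 unchanged)
Conditions: KOH (50% aq, excess), EtOH/THF, rt
Reagents that add atoms: none
Why: Claisen–Schmidt aldol condensation; only 23 can enolise and only 22 has an aldehyde, dehydration gives the conjugated E-enone, and the unit 1 flavone sits as its 5-phenoxide, which lowers its sensitivity to hydroxide.

Step 14
Reactants: 24 (E)-4',6'-bis(benzyloxy)-2'-hydroxychalcone carrying unit 1
Product: 26 tetra-O-benzyl target (3,3'-di-O-benzyl unit 1 joined to the 5,7-di-O-benzyl flavonol of unit 2), via trans-dihydroflavonol 25 (not isolated)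
Conditions: 30% H2O2, 2 M NaOH, MeOH/THF, 0 °C to rt
Reagents that add atoms: hydrogen peroxide OO
Why: Algar–Flynn–Oyamada oxidation: alkaline peroxide should convert the 2'-hydroxychalcone into the trans-3-hydroxyflavanone 25 by oxidative closure of the phenoxide on the enone β-carbon (closing ring C of unit 2), and a second equivalent dehydrogenates 25 to the flavonol; the 3-benzyloxy flavone of unit 1 offers peroxide no reactive enone.

Step 15
Reactants: 26 tetra-O-benzyl target
Product: 27 CNP0190193.0 (target)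
Conditions: H2 (1 atm), 10% Pd/C, THF/MeOH, rt
Reagents that add atoms: none
Why: Catalytic hydrogenolysis should remove the four benzyl ethers, while the flavonol C2=C3 bonds (vinylogous esters), the aryl methyl ethers and the diaryl ether are not reduced at one atmosphere and room temperature.

**Compound list**

1 | comenic acid | O=C(O)c1cc(=O)c(O)co1 | starting material
2 | 6-bromo-5-hydroxy-4-oxo-4H-pyran-2-carboxylic acid | O=C(O)c1cc(=O)c(O)c(Br)o1 | intermediate
3 | benzyl 5-(benzyloxy)-6-bromo-4-oxo-4H-pyran-2-carboxylate | O=C(OCc1ccccc1)c1cc(=O)c(OCc2ccccc2)c(Br)o1 | intermediate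
4 | 2-(benzyloxy)phenol | Oc1ccccc1OCc1ccccc1 | starting material
5 | 2-(benzyloxy)-4-bromophenol | Oc1ccc(Br)cc1OCc1ccccc1 | intermediate
6 | 4-fluoro-3-methoxybenzaldehyde | COc1cc(C=O)ccc1F | starting material
7 | 4-[2-(benzyloxy)-4-bromophenoxy]-3-methoxybenzaldehyde | COc1cc(C=O)ccc1Oc1ccc(Br)cc1OCc1ccccc1 | intermediate
8 | 2-{4-[2-(benzyloxy)-4-bromophenoxy]-3-methoxyphenyl}-1,3-dioxolane | COc1cc(C2OCCO2)ccc1Oc1ccc(Br)cc1OCc1ccccc1 | intermediate
9 | 2-{3-(benzyloxy)-4-[4-(1,3-dioxolan-2-yl)-2-methoxyphenoxy]phenyl}-4,4,5,5-tetramethyl-1,3,2-dioxaborolane | COc1cc(C2OCCO2)ccc1Oc1ccc(B2OC(C)(C)C(C)(C)O2)cc1OCc1ccccc1 | intermediate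
10 | benzyl 6-Ar-5-(benzyloxy)-4-oxo-4H-pyran-2-carboxylate | O=C(OCc1ccccc1)c1cc(=O)c(OCc2ccccc2)c(-c2ccc(Oc3ccc(C4OCCO4)cc3OC)c(OCc3ccccc3)c2)o1 | intermediate
11 | lithium 6-Ar-5-(benzyloxy)-4-oxo-4H-pyran-2-carboxylate | [Li+].[O-]C(=O)c1cc(=O)c(OCc2ccccc2)c(-c2ccc(Oc3ccc(C4OCCO4)cc3OC)c(OCc3ccccc3)c2)o1 | intermediate
12 | 6-Ar-5-(benzyloxy)-4-oxo-4H-pyran-2-carboxylic isobutyl carbonic anhydride | CC(C)COC(=O)OC(=O)c1cc(=O)c(OCc2ccccc2)c(-c2ccc(Oc3ccc(C4OCCO4)cc3OC)c(OCc3ccccc3)c2)o1 | intermediate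
13 | 2-Ar-3-(benzyloxy)-6-(diazoacetyl)-4H-pyran-4-one | [N-]=[N+]=CC(=O)c1cc(=O)c(OCc2ccccc2)c(-c2ccc(Oc3ccc(C4OCCO4)cc3OC)c(OCc3ccccc3)c2)o1 | intermediate
14 | chloroacetaldehyde dimethyl acetal | COC(CCl)OC | starting material
15 | (Z)-1-chloro-2-methoxyethene (the E isomer would react the same way) | CO/C=C\Cl | intermediate
16 | sodium methoxyethynide | [Na+].[C-]#COC | intermediate
17 | methoxyacetylene | COC#C | intermediate
18 | [6-Ar-5-(benzyloxy)-4-oxo-4H-pyran-2-yl]ketene | O=C=Cc1cc(=O)c(OCc2ccccc2)c(-c2ccc(Oc3ccc(C4OCCO4)cc3OC)c(OCc3ccccc3)c2)o1 | intermediate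
19 | 4-[6-Ar-5-(benzyloxy)-4-oxo-4H-pyran-2-yl]-3-methoxycyclobut-2-en-1-one (racemic, one enantiomer drawn) | COC1=CC(=O)[C@@H]1c1cc(=O)c(OCc2ccccc2)c(-c2ccc(Oc3ccc(C4OCCO4)cc3OC)c(OCc3ccccc3)c2)o1 | intermediate
20 | 4-[6-Ar-5-(benzyloxy)-4-oxo-4H-pyran-2-yl]-3-methoxybuta-1,3-dien-1-one (ketene arm cis to the pyranone across the C7=C8 bond) | O=C=C/C(OC)=C\c1cc(=O)c(OCc2ccccc2)c(-c2ccc(Oc3ccc(C4OCCO4)cc3OC)c(OCc3ccccc3)c2)o1 | intermediate
21 | 2-Ar-3-(benzyloxy)-5-hydroxy-7-methoxy-4H-chromen-4-one | COc1cc(O)c2c(=O)c(OCc3ccccc3)c(-c3ccc(Oc4ccc(C5OCCO5)cc4OC)c(OCc4ccccc4)c3)oc2c1 | intermediate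
22 | 4-{2-(benzyloxy)-4-[3-(benzyloxy)-5-hydroxy-7-methoxy-4-oxo-4H-chromen-2-yl]phenoxy}-3-methoxybenzaldehyde | COc1cc(O)c2c(=O)c(OCc3ccccc3)c(-c3ccc(Oc4ccc(C=O)cc4OC)c(OCc4ccccc4)c3)oc2c1 | intermediate
23 | 1-[2,4-bis(benzyloxy)-6-hydroxyphenyl]ethanone | CC(=O)c1c(O)cc(OCc2ccccc2)cc1OCc1ccccc1 | starting material
24 | (E)-1-[2,4-bis(benzyloxy)-6-hydroxyphenyl]-3-{4-[2-(benzyloxy)-4-(3-(benzyloxy)-5-hydroxy-7-methoxy-4-oxo-4H-chromen-2-yl)phenoxy]-3-methoxyphenyl}prop-2-en-1-one | COc1cc(O)c2c(=O)c(OCc3ccccc3)c(-c3ccc(Oc4ccc(/C=C/C(=O)c5c(O)cc(OCc6ccccc6)cc5OCc5ccccc5)cc4OC)c(OCc4ccccc4)c3)oc2c1 | intermediate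
25 | trans-5,7-bis(benzyloxy)-2-{4-[2-(benzyloxy)-4-(3-(benzyloxy)-5-hydroxy-7-methoxy-4-oxo-4H-chromen-2-yl)phenoxy]-3-methoxyphenyl}-3-hydroxychroman-4-one (racemic, 2R,3R drawn) | COc1cc(O)c2c(=O)c(OCc3ccccc3)c(-c3ccc(Oc4ccc([C@H]5Oc6cc(OCc7ccccc7)cc(OCc7ccccc7)c6C(=O)[C@@H]5O)cc4OC)c(OCc4ccccc4)c3)oc2c1 | intermediate
26 | 5,7-bis(benzyloxy)-2-{4-[2-(benzyloxy)-4-(3-(benzyloxy)-5-hydroxy-7-methoxy-4-oxo-4H-chromen-2-yl)phenoxy]-3-methoxyphenyl}-3-hydroxy-4H-chromen-4-one (tetra-O-benzyl target) | COc1cc(O)c2c(=O)c(OCc3ccccc3)c(-c3ccc(Oc4ccc(-c5oc6cc(OCc7ccccc7)cc(OCc7ccccc7)c6c(=O)c5O)cc4OC)c(OCc4ccccc4)c3)oc2c1 | intermediate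
27 | CNP0190193.0 | COc1cc(O)c2c(=O)c(O)c(-c3ccc(Oc4ccc(-c5oc6cc(O)cc(O)c6c(=O)c5O)cc4OC)c(O)c3)oc2c1 | target

**Step count and risk**

Total step count: 15. Longest linear sequence: 12 steps (steps 3, 4, 5, 6, 7, 8, 9, 11, 12, 13, 14, 15, from 4).

Steps most likely to fail:

1. Step 11 (bears the new-method label). The pyranone chromophore may be excited instead of the diazo group, or the ketene may oligomerise or fail to close onto the pyranone carbon, so that ring A of unit 1 does not form. The fallback builds unit 1 by known chalcone chemistry, sets out from 8 and returns at 22. Bromine–lithium exchange on 8 (n-BuLi, THF, −78 °C) and formylation with DMF would give 3-(benzyloxy)-4-[4-(1,3-dioxolan-2-yl)-2-methoxyphenoxy]benzaldehyde F1. Commercial 1-(2,6-dihydroxy-4-methoxyphenyl)ethanone would be mono-protected (MOMCl, i-Pr2NEt, CH2Cl2) to 1-[2-hydroxy-4-methoxy-6-(methoxymethoxy)phenyl]ethanone F2. Claisen–Schmidt condensation of F1 and F2 (KOH, EtOH) would give the (E)-chalcone F3, and Algar–Flynn–Oyamada oxidation (H2O2, NaOH, MeOH) the 3-hydroxy-7-methoxy-5-(methoxymethoxy)flavone F4. Benzylation of the 3-hydroxyl (BnBr, K2CO3, DMF) would give the 3-benzyl ether F5, and aqueous HCl in THF/MeOH at 50 °C would remove the MOM group and the dioxolane together to reach 22.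

2. Step 14. The chalcone may cyclise through its α-carbon to the aurone, as 6'-alkoxy-2'-hydroxychalcones tend to do, and prolonged alkali may open the pyranone of unit 1. The fallback separates epoxidation from cyclisation, sets out from 22 and returns at 26. Ketone 23 would be protected (NaH, MOMCl, DMF) as 1-[2,4-bis(benzyloxy)-6-(methoxymethoxy)phenyl]ethanone F6 and condensed with 22 (KOH, EtOH/THF) to the 2'-O-MOM (E)-chalcone F7. With its phenol masked, F7 can only be epoxidised by H2O2/NaOH, to the trans-epoxide F8. HCl in MeOH/THF would then remove the MOM group and let the phenol open the epoxide at the benzylic carbon to give the trans-dihydroflavonol 25, here isolated. Dehydrogenation of 25 with I2 and KOAc in AcOH at 90 °C would give 26.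

3. Step 9. Diazomethane may add as a 1,3-dipole to the electron-poor pyranone double bond, or attack the carbonate carbonyl of the mixed anhydride, instead of being acylated cleanly. The fallback introduces the diazo group by diazo transfer to a methyl ketone, sets out from 11 and returns at 13. Salt 11 would be converted through anhydride 12 with MeNHOMe·HCl and N-methylmorpholine into the N-methoxy-N-methylamide F9. MeMgBr (THF, −78 °C, NH4Cl work-up) would give the 6-acetyl pyranone F10. Enolisation with LiN(SiMe3)2, trifluoroacetylation with CF3CO2CH2CF3 and NH4Cl work-up would give the trifluoroacetyl diketone F11, and detrifluoroacetylative diazo transfer (MsN3, Et3N, H2O, MeCN) would give 13.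

**Further compounds**

F1 | step 11 | 3-(benzyloxy)-4-[4-(1,3-dioxolan-2-yl)-2-methoxyphenoxy]benzaldehyde | COc1cc(C2OCCO2)ccc1Oc1ccc(C=O)cc1OCc1ccccc1
F2 | step 11 | 1-[2-hydroxy-4-methoxy-6-(methoxymethoxy)phenyl]ethanone | COCOc1cc(OC)cc(O)c1C(C)=O
F3 | step 11 | (E)-1-[2-hydroxy-4-methoxy-6-(methoxymethoxy)phenyl]-3-Ar-prop-2-en-1-one | COCOc1cc(OC)cc(O)c1C(=O)/C=C/c1ccc(Oc2ccc(C3OCCO3)cc2OC)c(OCc2ccccc2)c1
F4 | step 11 | 2-Ar-3-hydroxy-7-methoxy-5-(methoxymethoxy)-4H-chromen-4-one | COCOc1cc(OC)cc2oc(-c3ccc(Oc4ccc(C5OCCO5)cc4OC)c(OCc4ccccc4)c3)c(O)c(=O)c12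
F5 | step 11 | 2-Ar-3-(benzyloxy)-7-methoxy-5-(methoxymethoxy)-4H-chromen-4-one | COCOc1cc(OC)cc2oc(-c3ccc(Oc4ccc(C5OCCO5)cc4OC)c(OCc4ccccc4)c3)c(OCc3ccccc3)c(=O)c12
F6 | step 14 | 1-[2,4-bis(benzyloxy)-6-(methoxymethoxy)phenyl]ethanone | COCOc1cc(OCc2ccccc2)cc(OCc2ccccc2)c1C(C)=O
F7 | step 14 | (E)-1-[2,4-bis(benzyloxy)-6-(methoxymethoxy)phenyl]-3-{4-[2-(benzyloxy)-4-(3-(benzyloxy)-5-hydroxy-7-methoxy-4-oxo-4H-chromen-2-yl)phenoxy]-3-methoxyphenyl}prop-2-en-1-one | COCOc1cc(OCc2ccccc2)cc(OCc2ccccc2)c1C(=O)/C=C/c1ccc(Oc2ccc(-c3oc4cc(OC)cc(O)c4c(=O)c3OCc3ccccc3)cc2OCc2ccccc2)c(OC)c1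
F8 | step 14 | trans-epoxide of F7 (racemic, one enantiomer drawn) | COCOc1cc(OCc2ccccc2)cc(OCc2ccccc2)c1C(=O)[C@H]1O[C@@H]1c1ccc(Oc2ccc(-c3oc4cc(OC)cc(O)c4c(=O)c3OCc3ccccc3)cc2OCc2ccccc2)c(OC)c1
F9 | step 9 | 6-Ar-5-(benzyloxy)-N-methoxy-N-methyl-4-oxo-4H-pyran-2-carboxamide | CON(C)C(=O)c1cc(=O)c(OCc2ccccc2)c(-c2ccc(Oc3ccc(C4OCCO4)cc3OC)c(OCc3ccccc3)c2)o1
F10 | step 9 | 6-acetyl-2-Ar-3-(benzyloxy)-4H-pyran-4-one | CC(=O)c1cc(=O)c(OCc2ccccc2)c(-c2ccc(Oc3ccc(C4OCCO4)cc3OC)c(OCc3ccccc3)c2)o1
F11 | step 9 | 1-[6-Ar-5-(benzyloxy)-4-oxo-4H-pyran-2-yl]-4,4,4-trifluorobutane-1,3-dione | O=C(CC(=O)C(F)(F)F)c1cc(=O)c(OCc2ccccc2)c(-c2ccc(Oc3ccc(C4OCCO4)cc3OC)c(OCc3ccccc3)c2)o1
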